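## Structural features

The target is a germacranolide of the furanoheliangolide type. Its ten-membered carbocycle C1–C10 is bridged by an ether oxygen between C3 and C10, so that O, C3, C2, C1 and C10 form a 3(2H)-furanone and the core is an 11-oxabicyclo[6.2.1]undecane. The furanone enone is extended by the Z olefin C4=C5 (C15 methyl on C4), and a γ-lactone (O–C12(=O)–C11) is cis-fused to the large ring at C6–C7. There are six stereocentres. Five are contiguous along C6–C7–C8–C9–C10 (lactone oxygen, ring junction, angelate, free secondary alcohol, quaternary carbon with the C14 methyl and the bridging oxygen). The sixth, C11, sits on C7 and is a tertiary alcohol carrying CH2Cl (C13). The fragile points are the chlorohydrin (base closes it to the 11,13-epoxide), the angelate (Z to E isomerisation, migration to the C9 hydroxyl), the β-hydroxy ketone C9–C10–C1 (retro-aldol expelling an aromatic furanolate) and the cross-conjugated dienone. The real difficulty is twofold: closing the strained oxygen-bridged medium ring, and placing the C11 hydroxyl on the concave face of the cis-fused lactone, syn to C8, the face that a reagent attacking an 11,13-olefin or a lactone enolate would avoid. The key step uses the fact that C11 is bonded to C7 and, through C12 and the lactone oxygen, to C6, while C8 and C9 are both oxygenated. A chloropyruvate held on the C6 oxygen of a six-membered cyclic ether can reach C7 of a C7=C8 olefin whose C9–H lies next to the ring oxygen; one ene reaction then makes the lactone, C7 and C11, and leaves C8=C9 as an enol ether at the oxidation level of C8–OH plus a C9 aldehyde.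

Atoms keep the germacrane numbers C1–C15 of the target in every intermediate.

## Logic of the disconnections

**29 ⇐ 28 ⇐ 26 + 27.** The bonds cut are the C8–O ester bond, with inversion at C8, and the O–Si bonds at C9 and C11. The angelate is the most base- and nucleophile-sensitive group and is therefore introduced last. The glycal oxidation used earlier can only deliver the C8 oxygen on the face away from the lactone, so the esterification must also invert C8. The gain is that all earlier chemistry runs on a robust silyl ether at C8. The demand is a clean SN2 displacement at a carbinol flanked by two branched carbons, without Z/E isomerisation of the acid, and with the C9 and C11 oxygens masked.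

**26 ⇐ 25 ⇐ 24.** The bond cut is C4=C5, the only ring bond whose formation sets no stereocentre. Cutting it opens the bridged ten-membered ring to an acyclic diene whose two halves are joined only through C9–C10. The forward ring-closing metathesis must engage a 1,1-disubstituted olefin that is part of a dienone; the ring itself enforces the Z geometry. A selective unveiling of the C8 hydroxyl (25 to 26) follows the ring closure.

**24 ⇐ 23 ⇐ 22.** Cut is the terminal C5=CH2 carbon and the C5 oxidation level. C5 arrives from the sugar as CH2–O, so no carbon framework has to be built. The demand is to oxidise only the primary silyl ether among four silyl ethers and to keep C6, now α to an aldehyde, from epimerising.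

**22 ⇐ 21 ⇐ 13 + 19.** The bond cut is C9–C10. This separates the whole furanone from the lactone-bearing aldehyde and turns the quaternary centre C10 into an enolate carbon. It is the most convergent cut, and it creates C9 and C10 together. The forward aldol must be Felkin-selective at C9 relative to the C8 silyl ether, must pass through a closed transition state for C10, and must be quenched before the adduct can revert.

**19 ⇐ 18 ⇐ 15 + 16, and 15 ⇐ 14.** Cuts are the O–C3 bond (oxa-Michael closure of the furanone) and the C1–C2 bond (acetylide plus Weinreb amide). The furanone is reduced to a lactate derivative and an enyne, both bought. The demand is 1,4- rather than 1,6-addition to the enynone.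

**13 ⇐ 12 ⇐ 11 ⇐ 10.** No skeletal bond is cut. C9 is carried as an acetal and then a dithiane until the three hydroxyls at C5, C8 and C11 are silylated in one operation. The demand is an acetal-to-dithioacetal exchange that opens both C9–O bonds of a bicyclic acetal.

**10 ⇐ 8.** Cuts are the C8–O bond and the C9–O11 bond. Oxidising the enol ether gives C8–OH and stores C9 at the aldehyde level. The C11 hydroxyl, which lies directly under C9, is used to trap the epoxide. The demand is attack of the oxidant on the convex face only.

**8 ⇐ 7.** The bond cut is C7–C11, together with the lactone ring. The bicyclic chlorohydrin lactone with three stereocentres reverts to a monocyclic ester with one stereocentre. The demand is an intramolecular carbonyl-ene reaction through an ester tether, faster than ionisation of the allylic ester.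

**7 ⇐ 3 + 5, 3 ⇐ 2 ⇐ 1, and 5 ⇐ 4.** Cuts are the ester C–O bond, the acetate, and the C7–O bond of the glycal (restored as C–H by allylic reduction); on the acid side, the C–Cl bond. Everything reduces to a catalogue glycal and pyruvic acid. The demand is acylation with an α-chloro-α-keto acid without alkylating the base.

## Other disconnections considered

**Alternative 1:** The cut is C1–C10 of the ten-membered ring, made at the price of breaking C3–C8 of a six-membered ring. In the forward direction KH deprotonates a C8 carbinol and a [3,3] anionic oxy-Cope shift of the array C1=C2–C3–C8–C9=C10 expands the ring to the C8 enolate of ketone A1.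
- In its favour: the medium ring and the oxygen bridge arise in one concerted, strain-driven step from a compact bicycle derived from the chiral pool, with no high dilution. The Z C4=C5 olefin and the C6/C7 relationship are already in the six-membered ring. The enolate produced could be oxidised at C9 directly.
- Against it here: A1 has no oxygen at C1, C9 or C12 and no C11 functionality. The sequence would therefore end with allylic oxidation to the furanone, α-hydroxylation, ketone reduction, oxidation of the cyclic ether to the lactone, and conversion of the 11,13-olefin to the chlorohydrin. In that last operation the C11 hydroxyl would have to be placed on the concave face, against the normal bias of the reagent.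
- Comparison: on ring construction this alternative is the better plan (pericyclic, no entropy problem, geometry of C4=C5 given). On mechanism both plans rest on a pericyclic key step with a predictable stereochemical course, so they are equal there. On the stereotriad C6/C7/C11 and on oxidation-state economy the chosen plan is better, because its key step delivers the lactone, the chlorohydrin and the C8/C9 oxidation level at once. Step counts are likely similar; the alternative spends its steps late, on a precious macrocycle.

**Alternative 2:** The cut is C1–C2. In the forward direction CrCl2 (divalent chromium) with catalytic NiCl2 converts an iodoalkyne terminus at C2 into an alkynylchromium that adds to a C1 aldehyde on C10 and closes the ten-membered ring to the enynol A2. Oxidation to the ynone and oxa-Michael closure by the C10 oxygen would then give the furanone.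
- In its favour: all six stereocentres, the angelate and the chlorohydrin lactone are in place before cyclisation. The chromium chemistry tolerates esters, a neopentyl chloride and silyl ethers. The new C1 centre is removed by oxidation. The furanone is formed last under mild conditions, which avoids both the furanolate aldol and the retro-aldol problem. No inversion at C8 is needed.
- Against it here: a ten-membered ring that contains both a linear C≡C unit and a cis olefin is strained, so the closure needs high dilution and a large excess of toxic chromium salt. The C10 tertiary carbinol must be made stereoselectively in a separate acyclic step. The angelate has to survive several steps.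
- Comparison: on late-stage risk at C8 and C10 this alternative is the better plan. On ring strain in the closing step the chosen plan is better, since its metathesis closes a ring without an sp segment. On the lactone portion the alternative says nothing, and there the chosen ene step is at least its equal; the lactone of step 5 could in fact serve as a building block for this route. Step economy is about equal.

**Alternative 3:** The cut is C5–C6. In the forward direction catalytic CrCl2 (divalent chromium, with NiCl2), regenerated at a cathode, turns a Z vinyl iodide at C5 into a vinylchromium that adds to a C6 aldehyde and closes the ring to carbinol A3. Lactonisation of the C6 hydroxyl onto the C12 methyl ester would follow.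
- In its favour: chromium is used catalytically. The Z geometry is carried through with retention. The furanone and the angelate are pre-installed. The lactone closes spontaneously if C6 has the right configuration.
- Against it here: C6 is created in the macrocyclisation with no evident control, and the wrong epimer cannot form the cis lactone. The acyclic precursor must already contain C7 and the C11 chlorohydrin ester, which would have to be made without the ring template. A β-hydroxy aldehyde (C6 aldehyde, C11 hydroxyl) is prone to retro-aldol and elimination. The dienone and the chloride must survive reducing conditions.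
- Comparison: on reagent economy and on avoiding a late inversion at C8 this alternative is the better plan. On the size of ring closed the two are equal. On C6, C7 and C11 the chosen plan is better, because C6 comes from the sugar and the other two follow from it in the key step. Step economy is probably lower for the alternative, since its acyclic precursor is the more complex one.

Key step: step 5

Remark on the chemistry: 3,4-di-O-acetyl-L-arabinal is taken as a catalogue compound (otherwise three routine steps from L-arabinose). The C10 centre of the furanone is erased at the enolate stage, so racemic ethyl lactate is used.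

## Steps

Step 1
Reactants: 1 3,4-di-O-acetyl-L-arabinal
Product: 2 (R)-3,6-dihydro-2H-pyran-3-yl acetate
Conditions: Et3SiH, BF3·OEt2, CH2Cl2, −20 → 0 °C
Reagents that add atoms: none
Why: Ferrier-type reductive allylic transposition: BF3 ionises the allylic C7 acetate and the silane delivers hydride to C9; C6 is not involved and remains as the single stereocentre (R).

Step 2
Reactants: 2 (R)-3,6-dihydro-2H-pyran-3-yl acetate
Product: 3 (R)-3,6-dihydro-2H-pyran-3-ol
Conditions: K2CO3 (0.1 equiv), MeOH, 0 °C → rt
Reagents that add atoms: none
Why: Base-catalysed transesterification (methanolysis) of the acetate; the volatile, water-soluble alcohol is concentrated cold and used without distillation to dryness.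

Step 3
Reactants: 4 pyruvic acid
Product: 5 3-chloropyruvic acid
Conditions: SO2Cl2, neat, 25–30 °C
Reagents that add atoms: sulfuryl chloride, ClS(Cl)(=O)=O
Why: Ionic α-chlorination of the enol of the keto acid with sulfuryl chloride, which stops at the monochloride on the methyl carbon.

Step 4
Reactants: 5 3-chloropyruvic acid; 3 (R)-3,6-dihydro-2H-pyran-3-ol
Product: 7 (R)-3,6-dihydro-2H-pyran-3-yl 3-chloro-2-oxopropanoate, via 3-chloro-2-oxopropanoyl chloride 6 (not isolated)
Conditions: Cl2CHOMe, 50 °C, then evaporate; 3, 2,6-lutidine, CH2Cl2, −40 → 0 °C
Reagents that add atoms: none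
Why: Acid chloride formation with dichloromethyl methyl ether (the standard way to pyruvoyl chlorides) followed by O-acylation; a hindered pyridine is used because unhindered amine bases or acyl-transfer catalysts would be alkylated at CH2Cl, and C6 is not touched.

Step 5
Reactants: 7 (R)-3,6-dihydro-2H-pyran-3-yl 3-chloro-2-oxopropanoate
Product: 8 (3R,3aR,7aR)-3-(chloromethyl)-3-hydroxy-3,3a,7,7a-tetrahydro-2H-furo[2,3-c]pyran-2-one (cis-fused enol-ether lactone; C6, C7 and C11 as in the target)
Conditions: Me2AlCl (1.5 equiv), CH2Cl2 (0.02 M), −78 → −20 °C; aq. KNa tartrate
Reagents that add atoms: none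
Why: Intramolecular carbonyl-ene reaction: the Lewis-acid-bound ketone carbon C11 bonds to C7 while the C9 hydrogen on the same ring face moves to the ketone oxygen through a six-centre array and the olefin shifts to C8=C9; the closest known reaction type is the Lewis-acid-promoted ene cyclisation of olefinic α-keto esters and aldehydes in which the tether joins the enophile to the olefin terminus. The γ-lactone closes in the 5-exo mode at the ketone (C7 to C11, C=O outside the new ring), which requires the ester to turn into its less stable s-cis rotamer. C7 is set by the three-atom tether, which can deliver C11 only to the face of C7 that carries the C6 oxygen, so the fusion is cis; C11 is set by the need of the carbonyl oxygen to reach H–C9 over the ring, which puts OH on the concave face syn to C8 and CH2Cl outside. Regiochemistry needs no control, because the only other allylic hydrogen (on C6) lies on the face opposite to the tether. The step must outrun two competitors: ionisation or 1,3-shift of the allylic α-keto ester, which would racemise the substrate because the transposed ester is its mirror image, and acid-induced addition of the new C11 hydroxyl to the enol ether. Me2AlCl answers both: it binds the ketone oxygen alone (a chelate would hold the two carbonyls coplanar, whereas closure needs them nearly perpendicular), it acts at low temperature, and it removes the transferred proton as methane so that the product stays an aluminium alkoxide until work-up. The olefin lies between two allylic C–O bonds and is not electron-rich; the driving force is the doubly activated ketone and the enol-ether conjugation that develops at C8=C9.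

Step 6
Reactants: 8 cis-fused enol-ether lactone
Product: 10 tricyclic acetal in which C9 is bonded to the pyran oxygen and to O11 (five-membered ring O11–C11–C7–C8–C9) and C8 carries a free hydroxyl trans to the C7–C11 bond, via 8,9-epoxide 9 (not isolated)
Conditions: DMDO, acetone/CH2Cl2, −20 → 0 °C; evaporate; ZnCl2 (0.1 equiv), THF, 0 °C
Reagents that add atoms: dimethyldioxirane, CC1(C)OO1
Why: Glycal epoxidation on the convex face, anti to the fully substituted C7 substituent, then 5-exo opening of the epoxide at the anomeric carbon C9 by the C11 hydroxyl that the ene step left directly under C9 (inversion at C9); C8–OH is thereby set on the face away from the lactone (epimeric to the target), C9 is stored as an acetal, and the chlorohydrin oxygen is tied up.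

Step 7
Reactants: 10 tricyclic acetal
Product: 11 γ-lactone with CH2OH on C6, OH and CH2Cl on C11, and on C7 a CH(OH) group (C8) bearing a 1,3-dithian-2-yl group (C9); C6, C7, C11 as in the target, C8 epimeric
Conditions: HS(CH2)3SH, BF3·OEt2, CH2Cl2, −20 → 0 °C
Reagents that add atoms: propane-1,3-dithiol, SCCCS
Why: Lewis-acid acetal-to-dithioacetal exchange, the reaction that opens aldoses and anhydro sugars to open-chain dithioacetals; the second C–S bond forms intramolecularly, which pulls both C9–O bonds open, and no stereocentre is involved.

Step 8
Reactants: 11 dithiane triol
Product: 12 tris(triethylsilyl) ether of 11 (O5, O8 and O11 silylated)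
Conditions: TESOTf (4 equiv), 2,6-lutidine, CH2Cl2, −78 → 0 °C
Reagents that add atoms: triethylsilyl trifluoromethanesulfonate, CC[Si](CC)(CC)OS(=O)(=O)C(F)(F)F
Why: Silyl triflate silylation reaches primary, secondary and tertiary hydroxyls in one operation; the tertiary silyl ether blocks epoxide formation from the chlorohydrin in the basic steps that follow.

Step 9
Reactants: 12 tris(triethylsilyl) dithiane
Product: 13 C9 aldehyde (α-triethylsilyloxy aldehyde; O5, O8, O11 silylated)
Conditions: I2, NaHCO3, acetone/H2O, 0 °C
Reagents that add atoms: water, O
Why: Iodine-mediated hydrolysis of the dithioacetal under bicarbonate buffer, mild enough for the silyl ethers and for the epimerisable C8 centre; the aldehyde is used at once.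

Step 10
Reactants: 14 ethyl lactate (racemic)
Product: 15 2-hydroxy-N-methoxy-N-methylpropanamide
Conditions: MeNH(OMe)·HCl, iPrMgCl, THF, −20 → 0 °C
Reagents that add atoms: N,O-dimethylhydroxylamine hydrochloride, CNOC.Cl
Why: Weinreb amide formation from an ester with the magnesium amide of the hydroxylamine; the free hydroxyl is carried as its magnesium alkoxide.

Step 11
Reactants: 15 2-hydroxy-N-methoxy-N-methylpropanamide; 16 2-methylbut-1-en-3-yne
Product: 18 2-hydroxy-6-methylhept-6-en-4-yn-3-one, via lithium 3-methylbut-3-en-1-ynide 17 (not isolated)
Conditions: 16, n-BuLi (2.3 equiv), THF, −78 °C; then 15, −78 → 0 °C; aq. NH4Cl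
Reagents that add atoms: none
Why: Acetylide addition to a Weinreb amide stops at the ketone through the chelated tetrahedral intermediate; one extra equivalent of acetylide covers the hydroxyl.

Step 12
Reactants: 18 2-hydroxy-6-methylhept-6-en-4-yn-3-one
Product: 19 2-methyl-5-(prop-1-en-2-yl)furan-3(2H)-one
Conditions: Et2NH, EtOH, rt; then AcOH, H2O
Reagents that add atoms: none
Why: Classical furanone synthesis from an α'-hydroxy ynone: the amine adds 1,4 to the ynone and the hydroxyl then displaces it by addition–elimination at C3 (net 5-endo oxa-Michael closure).

Step 13
Reactants: 13 C9 aldehyde; 19 2-methyl-5-(prop-1-en-2-yl)furan-3(2H)-one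
Product: 21 aldol adduct with a free C9 hydroxyl and the complete furanone on C10 (C9 and C10 as in the target, C8 epimeric), via lithium furanolate 20 (not isolated)
Conditions: 19, LiN(iPr)2, THF, −78 °C; then 13, −78 °C; AcOH, −78 °C
Reagents that add atoms: none
Why: Aldol addition of a 3(2H)-furanone enolate (an aromatic 3-furanolate that reacts at the methyl-bearing carbon) to an α-silyloxy aldehyde: the polar Felkin–Anh model puts the new C9 oxygen anti to the C8 silyl ether, and a closed Zimmerman–Traxler transition state, with the methyl group cis to the enolate oxygen, places methyl syn to the new hydroxyl, which together give 9R,10R; the acidic quench at −78 °C forestalls retro-aldol and silyl migration.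

Step 14
Reactants: 21 aldol adduct
Product: 22 C9 tert-butyldimethylsilyl ether of 21
Conditions: TBSOTf, 2,6-lutidine, CH2Cl2, −78 → 0 °C
Reagents that add atoms: tert-butyldimethylsilyl trifluoromethanesulfonate, CC(C)(C)[Si](C)(C)OS(=O)(=O)C(F)(F)F
Why: Triflate silylation of a hindered secondary alcohol under weakly basic conditions; capping the β-hydroxy ketone removes the retro-aldol pathway for all later steps.

Step 15
Reactants: 22 fully silylated aldol adduct
Product: 23 C5 aldehyde (O8 and O11 as triethylsilyl ethers, O9 as tert-butyldimethylsilyl ether)
Conditions: (COCl)2, DMSO, CH2Cl2, −78 → −40 °C; then iPr2NEt, −78 → −20 °C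
Reagents that add atoms: none
Why: Swern conditions convert a primary triethylsilyl ether directly into the aldehyde, because activated DMSO attacks the least hindered silyl ether oxygen, while secondary and tertiary silyl ethers stay; the hindered amine and low temperature protect C6, which is now α to the aldehyde.

Step 16
Reactants: 23 C5 aldehyde
Product: 24 C5 vinyl compound (diene with the isopropenyl group of the furanone)
Conditions: Ph3PCH3Br, KN(SiMe3)2, THF, 0 °C; then 23, −78 → 0 °C
Reagents that add atoms: methyltriphenylphosphonium bromide, C[P+](c1ccccc1)(c1ccccc1)c1ccccc1.[Br-]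
Why: Wittig methylenation with a preformed ylide at low temperature; the aldehyde reacts well before the hindered vinylogous-ester ketone or the lactone.

Step 17
Reactants: 24 diene
Product: 25 macrocycle with the complete target skeleton (Z C4=C5; O8 and O11 as triethylsilyl ethers, O9 as tert-butyldimethylsilyl ether; C8 epimeric)
Conditions: second-generation Hoveyda–Grubbs catalyst, RuCl2(H2IMes)(=CH-C6H4-2-OiPr) (20 mol %), toluene (1 mM), 80 °C
Reagents that add atoms: none
Why: Ring-closing metathesis: the ruthenium carbene loads on the monosubstituted C5 vinyl group and closes onto the 1,1-disubstituted isopropenyl terminus with loss of ethylene; within the oxygen-bridged ring only the cis arrangement of C3 and C6 across C4=C5 is attainable, so the Z geometry is set by the ring.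

Step 18
Reactants: 25 tris-silylated macrocycle
Product: 26 C8 alcohol (O9 tert-butyldimethylsilyl and O11 triethylsilyl ethers retained)
Conditions: PPTS (0.2 equiv), MeOH/CH2Cl2, 0 °C
Reagents that add atoms: none
Why: Acid-catalysed methanolysis distinguishes silyl ethers by their environment: the secondary triethylsilyl ether leaves, while the secondary tert-butyldimethylsilyl ether and the tertiary triethylsilyl ether next to the lactone carbonyl remain; loss of the tertiary one would be harmless, since a tertiary alcohol does not enter the next step.

Step 19
Reactants: 26 C8 alcohol; 27 angelic acid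
Product: 28 C8 angelate with inverted C8 (all six stereocentres as in the target; O9 and O11 silylated)
Conditions: PPh3, DIAD, toluene, 0 °C → rt
Reagents that add atoms: none
Why: Mitsunobu esterification: SN2 displacement of the C8 alkoxyphosphonium group by the carboxylate inverts C8 to the S configuration of the target; the near-neutral medium preserves the Z geometry of the acid, and no other hydroxyl is free.

Step 20
Reactants: 28 bis-silylated angelate
Product: 29 CNP0272644.1 (target)
Conditions: HF·pyridine, pyridine, THF, 0 °C → rt
Reagents that add atoms: none
Why: Fluoride cleavage of both remaining silyl ethers under buffered acidic conditions; this avoids the basic fluoride sources that would invite epoxide closure of the chlorohydrin, retro-aldol at C9–C10 or migration of the angelate to O9.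

## Compound list

1 | 3,4-di-O-acetyl-L-arabinal | O1C=C[C@@H](OC(C)=O)[C@@H](OC(C)=O)C1 | starting material
2 | (R)-3,6-dihydro-2H-pyran-3-yl acetate | CC(=O)O[C@H]1COCC=C1 | intermediate
3 | (R)-3,6-dihydro-2H-pyran-3-ol | O[C@H]1COCC=C1 | intermediate
4 | pyruvic acid | CC(=O)C(=O)O | starting material
5 | 3-chloropyruvic acid (3-chloro-2-oxopropanoic acid) | OC(=O)C(=O)CCl | intermediate
6 | 3-chloro-2-oxopropanoyl chloride | ClCC(=O)C(Cl)=O | intermediate
7 | (R)-3,6-dihydro-2H-pyran-3-yl 3-chloro-2-oxopropanoate | C1=CCOC[C@@H]1OC(=O)C(=O)CCl | intermediate
8 | (3R,3aR,7aR)-3-(chloromethyl)-3-hydroxy-3,3a,7,7a-tetrahydro-2H-furo[2,3-c]pyran-2-one | C1=C[C@@H]2[C@H](CO1)OC(=O)[C@@]2(O)CCl | intermediate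
9 | 8,9-epoxide of 8, oxygen on the face opposite to the lactone | ClC[C@]1(O)C(=O)O[C@H]2CO[C@@H]3O[C@@H]3[C@@H]12 | intermediate
10 | tricyclic acetal (C9 bonded to the pyran oxygen and to O11; C8–OH trans to C7–C11) | ClC[C@]12O[C@@H]3OC[C@H](OC1=O)[C@H]2[C@H]3O | intermediate
11 | open-chain dithiane triol (lactone intact; OH at C5, C8, C11; 1,3-dithian-2-yl as C9; C8 epimeric to target) | OC[C@@H]1OC(=O)[C@@](O)(CCl)[C@@H]1[C@@H](O)C1SCCCS1 | intermediate
12 | tris(triethylsilyl) ether of 11 | CC[Si](CC)(CC)OC[C@@H]1OC(=O)[C@@](O[Si](CC)(CC)CC)(CCl)[C@@H]1[C@@H](O[Si](CC)(CC)CC)C1SCCCS1 | intermediate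
13 | C9 aldehyde with O5, O8, O11 as triethylsilyl ethers | CC[Si](CC)(CC)OC[C@@H]1OC(=O)[C@@](O[Si](CC)(CC)CC)(CCl)[C@@H]1[C@@H](O[Si](CC)(CC)CC)C=O | intermediate
14 | ethyl lactate (racemic) | CC(O)C(=O)OCC | starting material
15 | 2-hydroxy-N-methoxy-N-methylpropanamide | CC(O)C(=O)N(C)OC | intermediate
16 | 2-methylbut-1-en-3-yne | CC(=C)C#C | starting material
17 | lithium 3-methylbut-3-en-1-ynide | CC(=C)C#[C-].[Li+] | intermediate
18 | 2-hydroxy-6-methylhept-6-en-4-yn-3-one | CC(O)C(=O)C#CC(C)=C | intermediate
19 | 2-methyl-5-(prop-1-en-2-yl)furan-3(2H)-one | CC1OC(C(C)=C)=CC1=O | intermediate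
20 | lithium 2-methyl-5-(prop-1-en-2-yl)furan-3-olate | CC1=C([O-])C=C(C(C)=C)O1.[Li+] | intermediate
21 | aldol adduct (C9–OH free; furanone on C10; C9, C10 as in target, C8 epimeric) | CC[Si](CC)(CC)OC[C@@H]1OC(=O)[C@@](O[Si](CC)(CC)CC)(CCl)[C@@H]1[C@@H](O[Si](CC)(CC)CC)[C@@H](O)[C@@]1(C)OC(C(C)=C)=CC1=O | intermediate
22 | C9 tert-butyldimethylsilyl ether of 21 | CC[Si](CC)(CC)OC[C@@H]1OC(=O)[C@@](O[Si](CC)(CC)CC)(CCl)[C@@H]1[C@@H](O[Si](CC)(CC)CC)[C@@H](O[Si](C)(C)C(C)(C)C)[C@@]1(C)OC(C(C)=C)=CC1=O | intermediate
23 | C5 aldehyde | O=C[C@@H]1OC(=O)[C@@](O[Si](CC)(CC)CC)(CCl)[C@@H]1[C@@H](O[Si](CC)(CC)CC)[C@@H](O[Si](C)(C)C(C)(C)C)[C@@]1(C)OC(C(C)=C)=CC1=O | intermediate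
24 | C5 vinyl diene | C=C[C@@H]1OC(=O)[C@@](O[Si](CC)(CC)CC)(CCl)[C@@H]1[C@@H](O[Si](CC)(CC)CC)[C@@H](O[Si](C)(C)C(C)(C)C)[C@@]1(C)OC(C(C)=C)=CC1=O | intermediate
25 | macrocycle, O8 and O11 triethylsilyl, O9 tert-butyldimethylsilyl, C8 epimeric to target | CC[Si](CC)(CC)O[C@@H]1[C@@H]2[C@H](/C=C(/C)C3=CC(=O)[C@](C)(O3)[C@@H]1O[Si](C)(C)C(C)(C)C)OC(=O)[C@@]2(O[Si](CC)(CC)CC)CCl | intermediate
26 | macrocyclic C8 alcohol (8-epi), O9 and O11 silylated | O[C@@H]1[C@@H]2[C@H](/C=C(/C)C3=CC(=O)[C@](C)(O3)[C@@H]1O[Si](C)(C)C(C)(C)C)OC(=O)[C@@]2(O[Si](CC)(CC)CC)CCl | intermediate
27 | angelic acid ((Z)-2-methylbut-2-enoic acid) | C/C=C(/C)C(=O)O | starting material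
28 | target with O9 as tert-butyldimethylsilyl ether and O11 as triethylsilyl ether | C/C=C(/C)C(=O)O[C@H]1[C@@H]2[C@H](/C=C(/C)C3=CC(=O)[C@](C)(O3)[C@@H]1O[Si](C)(C)C(C)(C)C)OC(=O)[C@@]2(O[Si](CC)(CC)CC)CCl | intermediate
29 | CNP0272644.1 | C/C=C(/C)C(=O)O[C@H]1[C@@H]2[C@H](/C=C(/C)C3=CC(=O)[C@](C)(O3)[C@@H]1O)OC(=O)[C@@]2(O)CCl | target

## Step count and least certain steps

Total: 20 steps. Longest linear sequence: 16 steps (1 to 29 through steps 1, 2, 4–9 and 13–20); steps 3 and 10–12 are side branches.

**Step 5 (key step).** The fully substituted ketone carbon has to reach C7 inside a five-membered transition state through the disfavoured ester rotamer, and the olefin is electron-poor. Slow bond formation would give way to ionisation or 1,3-shift of the allylic α-keto ester (loss of enantiopurity, decomposition) or to methyl transfer from aluminium to the ketone.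

Fallback, from 3 back to 8: ring closure and creation of the quaternary centre are given to two separate steps.
- Acylation of 3 with bromoacetyl bromide and pyridine gives (R)-3,6-dihydro-2H-pyran-3-yl bromoacetate F1.
- AgNO3 in MeCN gives the nitrate ester F2, and NaOAc in DMSO gives the glyoxylate F3.
- The aldehyde is a smaller and much more reactive enophile; the same Me2AlCl ene closure should give the cis-fused α-hydroxy lactone F4, whose C11 configuration does not matter.
- TESOTf/2,6-lutidine gives the silyl ether F5.
- Its lithium enolate (LiN(SiMe3)2, THF, −78 °C) is alkylated with ICH2Cl from the convex face. This places CH2Cl outside and the silyloxy group on the concave face, giving the silyl ether F6.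
- HF·pyridine returns to 8.

**Step 13.** The lithium aldolate can revert, because the furanolate is an aromatic leaving group. A loose transition state at the hindered tetrasubstituted enolate would erode control at C9 and C10, and the C8 silyl group may migrate to the new alkoxide.

Fallback, from 19 back to 21: 19 is converted with TMSOTf/Et3N into the silyloxyfuran F7. F7 is combined with 13 under BF3·OEt2 at −78 °C in a Mukaiyama aldol. This has an open transition state and a non-chelating Lewis acid, so the Felkin preference is at its strongest, and no metal aldolate is formed that could revert. Aqueous work-up gives 21.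

**Step 17.** The carbene formed at C5 may fail to engage the hindered, electron-poor 1,1-disubstituted terminus. Cross-metathesis between vinyl groups would then give oligomers, and olefin migration could compete at the temperature needed.

Fallback, from 15 and 13 back to 25: C4–C5 is closed by a vinylogous aldol instead.
- 15 and but-1-ynyllithium give 2-hydroxyhept-4-yn-3-one F8; Et2NH then acid gives 5-ethyl-2-methylfuran-3(2H)-one F9.
- F9, deprotonated at C10 with LiN(iPr)2, adds to 13 as in step 13 to give the aldol adduct F10.
- TBSOTf gives the silyl ether F11, and the selective Swern oxidation gives the C5 aldehyde F12.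
- KN(SiMe3)2 at −78 °C under high dilution deprotonates the C4 methylene of the now 2,2-disubstituted furanone. The resulting intramolecular vinylogous aldol addition to C5 gives the macrocyclic carbinol F13.
- Dehydration (MsCl/Et3N, then DBU) gives the conjugated, ring-enforced Z olefin of 25.

**Step 19.** The displacement at C8 is flanked by two branched carbons. Elimination of the alkoxyphosphonium intermediate or simple failure of the SN2 step are the likely faults. Z to E isomerisation of the angelate by reversible phosphine addition is a lesser one.

Fallback, from 26 back to 28: Dess–Martin periodinane with NaHCO3 gives the C8 ketone F14. NaBH4/CeCl3 at −78 °C should deliver hydride anti to the C9 silyloxy group (Felkin sense, giving the 8,9-syn arrangement of the target) and so the inverted alcohol F15. Yamaguchi esterification with 27 (2,4,6-trichlorobenzoyl chloride, Et3N; DMAP, toluene) then gives 28 with retention.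

## Further compounds

F1 | step 5 | (R)-3,6-dihydro-2H-pyran-3-yl bromoacetate | BrCC(=O)O[C@H]1COCC=C1
F2 | step 5 | (R)-3,6-dihydro-2H-pyran-3-yl (nitrooxy)acetate | [O-][N+](=O)OCC(=O)O[C@H]1COCC=C1
F3 | step 5 | (R)-3,6-dihydro-2H-pyran-3-yl glyoxylate | O=CC(=O)O[C@H]1COCC=C1
F4 | step 5 | (3aS,7aR)-3-hydroxy-3,3a,7,7a-tetrahydro-2H-furo[2,3-c]pyran-2-one (C11 epimers) | C1=C[C@@H]2[C@H](CO1)OC(=O)C2O
F5 | step 5 | triethylsilyl ether of F4 | C1=C[C@@H]2[C@H](CO1)OC(=O)C2O[Si](CC)(CC)CC
F6 | step 5 | triethylsilyl ether of 8 | C1=C[C@@H]2[C@H](CO1)OC(=O)[C@@]2(O[Si](CC)(CC)CC)CCl
F7 | step 13 | trimethyl{[2-methyl-5-(prop-1-en-2-yl)furan-3-yl]oxy}silane | CC1=C(O[Si](C)(C)C)C=C(C(C)=C)O1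
F8 | step 17 | 2-hydroxyhept-4-yn-3-one | CCC#CC(=O)C(C)O
F9 | step 17 | 5-ethyl-2-methylfuran-3(2H)-one | CCC1=CC(=O)C(C)O1
F10 | step 17 | aldol adduct of 13 with F9 (C9–OH free) | CC[Si](CC)(CC)OC[C@@H]1OC(=O)[C@@](O[Si](CC)(CC)CC)(CCl)[C@@H]1[C@@H](O[Si](CC)(CC)CC)[C@@H](O)[C@@]1(C)OC(CC)=CC1=O
F11 | step 17 | C9 tert-butyldimethylsilyl ether of F10 | CC[Si](CC)(CC)OC[C@@H]1OC(=O)[C@@](O[Si](CC)(CC)CC)(CCl)[C@@H]1[C@@H](O[Si](CC)(CC)CC)[C@@H](O[Si](C)(C)C(C)(C)C)[C@@]1(C)OC(CC)=CC1=O
F12 | step 17 | C5 aldehyde from F11 | O=C[C@@H]1OC(=O)[C@@](O[Si](CC)(CC)CC)(CCl)[C@@H]1[C@@H](O[Si](CC)(CC)CC)[C@@H](O[Si](C)(C)C(C)(C)C)[C@@]1(C)OC(CC)=CC1=O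
F13 | step 17 | macrocyclic C5 carbinol (C4–C5 single bond, C4 and C5 epimers) | CC[Si](CC)(CC)O[C@@H]1[C@@H]2[C@H](C(O)C(C)C3=CC(=O)[C@](C)(O3)[C@@H]1O[Si](C)(C)C(C)(C)C)OC(=O)[C@@]2(O[Si](CC)(CC)CC)CCl
F14 | step 19 | macrocyclic C8 ketone | O=C1[C@@H]2[C@H](/C=C(/C)C3=CC(=O)[C@](C)(O3)[C@@H]1O[Si](C)(C)C(C)(C)C)OC(=O)[C@@]2(O[Si](CC)(CC)CC)CCl
F15 | step 19 | macrocyclic C8 alcohol with the C8 configuration of the target | O[C@H]1[C@@H]2[C@H](/C=C(/C)C3=CC(=O)[C@](C)(O3)[C@@H]1O[Si](C)(C)C(C)(C)C)OC(=O)[C@@]2(O[Si](CC)(CC)CC)CCl
A1 | alternative 1 | ring-expanded oxygen-bridged C8 ketone fused to a 3-methylenetetrahydrofuran | O=C1[C@@H]2[C@H](/C=C(/C)C3=CC[C@](C)(O3)C1)OCC2=C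
A2 | alternative 2 | ten-membered enynol (C1 epimers) | C/C=C(/C)C(=O)O[C@H]1[C@@H]2[C@H](/C=C(/C)C#CC(O)[C@](C)(O[Si](CC)(CC)CC)[C@@H]1O[Si](C)(C)C(C)(C)C)OC(=O)[C@@]2(O)CCl
A3 | alternative 3 | macrocyclic C6 carbinol with C12 methyl ester | C/C=C(/C)C(=O)O[C@H]1[C@H]([C@@H](O)/C=C(/C)C3=CC(=O)[C@](C)(O3)[C@@H]1O[Si](C)(C)C(C)(C)C)[C@](O)(CCl)C(=O)OC
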